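**Plan**

- Retrosynthesis: the formyl C=O goes back to the C=C of an aryl vinyl group; the two ester C–O bonds (phenol and primary alcohol) are cut to a diol and 3-methylbutanoic anhydride; the oxirane is cut at the two bonds of its CH2 carbon, CH2–C(quaternary) and CH2–O.
- The last cut is possible because the oxirane is terminal and 2,2-disubstituted: its CH2 is unsubstituted and the other ring carbon carries only the arene and a CH2O arm. That carbon and the ring oxygen are therefore the C=O of an aryl silyloxymethyl ketone, and the CH2 is a one-carbon sulfur ylide.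
- Forward: the ketone is assembled on 1-(4-bromo-2-hydroxyphenyl)ethanone (phenol silylation, silyl enol ether, Rubottom oxygenation, Stille vinylation). The oxirane, the only ring formed, is closed in step 6. Desilylation, double acylation and ozonolysis follow.
- Stereochemistry: the single stereocentre (quaternary oxirane carbon, R in the target) is set in step 6 by Re-face methylene transfer under a chiral LaLi3(binaphthoxide)3 complex. No later step touches its four bonds.

Key step: step 6

Assumption: the enantiomer of the lanthanum–lithium binaphthoxide catalyst is chosen to deliver the R epoxide, with the sense of induction checked on the first batch of 14.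

**Route**

Step 1
Reactants: 1 1-(4-bromo-2-hydroxyphenyl)ethanone; 2 chlorotri(propan-2-yl)silane
Product: 3 1-(4-bromo-2-{[tri(propan-2-yl)silyl]oxy}phenyl)ethanone
Conditions: iPr3SiCl (1.3 equiv), imidazole (2.5 equiv), DMF, rt to 40 °C
Reagents that add atoms: chlorotri(propan-2-yl)silane 2, CC(C)[Si](Cl)(C(C)C)C(C)C
Why: Imidazole-promoted O-silylation of a phenol is routine, and the bulky triisopropylsilyl ether is chosen because it should survive the Stille and ylide steps and is slow to migrate from oxygen to oxygen.

Step 2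
Reactants: 3 1-(4-bromo-2-{[tri(propan-2-yl)silyl]oxy}phenyl)ethanone; 4 tert-butyldimethylsilyl trifluoromethanesulfonate
Product: 5 tert-butyl{[1-(4-bromo-2-{[tri(propan-2-yl)silyl]oxy}phenyl)ethenyl]oxy}dimethylsilane
Conditions: tBuMe2SiOTf (1.3 equiv), Et3N (2.0 equiv), CH2Cl2, 0 °C to rt
Reagents that add atoms: tert-butyldimethylsilyl trifluoromethanesulfonate 4, CC(C)(C)[Si](C)(C)OS(=O)(=O)C(F)(F)F
Why: Soft enolisation of an aryl methyl ketone with a silyl triflate and triethylamine gives the only possible silyl enol ether, and the aryl silyl ether and the aryl bromide are inert to these conditions.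

Step 3
Reactants: 5 tert-butyl{[1-(4-bromo-2-{[tri(propan-2-yl)silyl]oxy}phenyl)ethenyl]oxy}dimethylsilane; 6 3-chloroperoxybenzoic acid
Product: 8 1-(4-bromo-2-{[tri(propan-2-yl)silyl]oxy}phenyl)-2-[(tert-butyldimethylsilyl)oxy]ethanone, via silyloxyoxirane 7 (not isolated)
Conditions: mCPBA (1.1 equiv), CH2Cl2, −20 to 0 °C
Reagents that add atoms: 3-chloroperoxybenzoic acid 6, OOC(=O)c1cccc(Cl)c1
Why: In this Rubottom oxidation the peracid epoxidises the electron-rich enol ether, the only alkene present at this stage, and the silyloxyoxirane 7 opens to an oxocarbenium ion in which the tert-butyldimethylsilyl group shifts to the new oxygen (1,4-silyl migration), which should give the α-silyloxy ketone directly.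

Step 4
Reactants: 8 1-(4-bromo-2-{[tri(propan-2-yl)silyl]oxy}phenyl)-2-[(tert-butyldimethylsilyl)oxy]ethanone; 9 tributyl(ethenyl)stannane
Product: 10 2-[(tert-butyldimethylsilyl)oxy]-1-(4-ethenyl-2-{[tri(propan-2-yl)silyl]oxy}phenyl)ethanone
Conditions: Bu3SnCH=CH2 (1.2 equiv), Pd(PPh3)4 (5 mol %), BHT (trace), toluene, 100 °C
Reagents that add atoms: tributyl(ethenyl)stannane 9, C=C[Sn](CCCC)(CCCC)CCCC
Why: In this Stille coupling the aryl bromide para to the acyl group is activated for oxidative addition to zerovalent palladium, the neutral base-free and fluoride-free medium should spare both silyl ethers and the enolisable ketone, and the vinyl group is introduced only now because it would not survive the peracid of step 3.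

Step 5
Reactants: 11 trimethylsulfoxonium chloride
Product: 12 dimethyloxosulfonium methylide (kept as a titrated THF solution)
Conditions: NaH (1.0 equiv, oil-free), THF, reflux; filtration under argon
Reagents that add atoms: none
Why: Deprotonation of the sulfoxonium salt by NaH in THF gives the ylide, and filtering off the insoluble NaCl should leave a salt-free solution that does not disturb the lanthanum–lithium catalyst of step 6.

Step 6
Reactants: 10 2-[(tert-butyldimethylsilyl)oxy]-1-(4-ethenyl-2-{[tri(propan-2-yl)silyl]oxy}phenyl)ethanone; 12 dimethyloxosulfonium methylide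
Product: 14 tert-butyl{[(2R)-2-(4-ethenyl-2-{[tri(propan-2-yl)silyl]oxy}phenyl)oxiran-2-yl]methoxy}dimethylsilane, via sulfoxonium betaine 13 (not isolated)
Conditions: 12 (1.2 equiv), LaLi3[1,1'-binaphthalene-2,2'-diolate]3 (5 mol %, whichever enantiomer gives the drawn configuration), (2,4,6-(MeO)3C6H2)3P=O (5 mol %), 5 Å MS, THF, rt
Reagents that add atoms: dimethyloxosulfonium methylide 12, C[S+](C)(=O)[CH2-]
Why: The ketone carbonyl binds to trivalent lanthanum while a lithium binaphthoxide arm holds the ylide; the ylide carbon adds to the carbonyl carbon (new C–C bond) to give betaine 13, whose alkoxide displaces dimethyl sulfoxide from the CH2–S carbon in a 3-exo-tet closure (new C–O bond, oxirane ring). The closest known reaction is the Corey–Chaykovsky epoxidation of aryl methyl ketones catalysed by LaLi3(binaphthoxide)3 with a triarylphosphine oxide. The quaternary stereocentre is set in the addition step by the binaphthoxide chirality, which must open the Re face of the ketone (ranking O > CH2OSi > aryl) to give the R epoxide. Facial discrimination rests on the size difference between the twisted ortho-silyloxyaryl group and the CH2OSi arm. Chemoselectivity is secured because the ketone is the only electrophile: the future aldehyde is a vinyl group, no ester is present, and the phenol carries the slow-migrating triisopropylsilyl group, so the betaine alkoxide should close the ring before silicon can shift to it.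

Step 7
Reactants: 14 tert-butyl{[(2R)-2-(4-ethenyl-2-{[tri(propan-2-yl)silyl]oxy}phenyl)oxiran-2-yl]methoxy}dimethylsilane
Product: 15 5-ethenyl-2-[(2S)-2-(hydroxymethyl)oxiran-2-yl]phenol
Conditions: Bu4NF (3 equiv), AcOH (3 equiv), THF, 0 °C to rt; crude product used at once
Reagents that add atoms: none
Why: Fluoride cleaves both Si–O bonds (the aryl silyl ether first, the primary one more slowly) while acetic acid protonates the phenoxide and alkoxide as they form so that the epoxide does not meet a free phenoxide; the stereocentre is untouched and its descriptor changes from R to S only because the ranking of the two CH2O arms changes.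

Step 8
Reactants: 15 5-ethenyl-2-[(2S)-2-(hydroxymethyl)oxiran-2-yl]phenol; 16 3-methylbutanoic anhydride
Product: 17 [(2R)-2-{4-ethenyl-2-[(3-methylbutanoyl)oxy]phenyl}oxiran-2-yl]methyl 3-methylbutanoate
Conditions: (iPrCH2CO)2O (3 equiv), Et3N (4 equiv), DMAP (0.1 equiv), CH2Cl2, 0 °C
Reagents that add atoms: 3-methylbutanoic anhydride 16, CC(C)CC(=O)OC(=O)CC(C)C
Why: DMAP-catalysed acylation should esterify the phenol and the primary alcohol in one operation, and the anhydride is preferred to the acid chloride so that neither chloride nor strong acid meets the benzylic epoxide.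

Step 9
Reactants: 17 [(2R)-2-{4-ethenyl-2-[(3-methylbutanoyl)oxy]phenyl}oxiran-2-yl]methyl 3-methylbutanoate; 18 ozone
Product: 20 [(2R)-2-{4-formyl-2-[(3-methylbutanoyl)oxy]phenyl}oxiran-2-yl]methyl 3-methylbutanoate (CNP0274578.1), via secondary ozonide 19 (not isolated)
Conditions: O3, CH2Cl2, −78 °C (Sudan red end point); then PPh3 (1.5 equiv), −78 °C to rt
Reagents that add atoms: ozone 18, [O-][O+]=O
Why: Ozonolysis by the Criegee pathway cleaves the only C=C bond, reduction of ozonide 19 with triphenylphosphine releases the aryl aldehyde, and the epoxide, the two esters and the acyloxy-deactivated arene should be inert to ozone at −78 °C.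

**Compound list**

1 | 1-(4-bromo-2-hydroxyphenyl)ethanone | CC(=O)c1ccc(Br)cc1O | starting material
2 | chlorotri(propan-2-yl)silane | CC(C)[Si](Cl)(C(C)C)C(C)C | starting material
3 | 1-(4-bromo-2-{[tri(propan-2-yl)silyl]oxy}phenyl)ethanone | CC(=O)c1ccc(Br)cc1O[Si](C(C)C)(C(C)C)C(C)C | intermediate
4 | tert-butyldimethylsilyl trifluoromethanesulfonate | CC(C)(C)[Si](C)(C)OS(=O)(=O)C(F)(F)F | starting material
5 | tert-butyl{[1-(4-bromo-2-{[tri(propan-2-yl)silyl]oxy}phenyl)ethenyl]oxy}dimethylsilane | C=C(O[Si](C)(C)C(C)(C)C)c1ccc(Br)cc1O[Si](C(C)C)(C(C)C)C(C)C | intermediate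
6 | 3-chloroperoxybenzoic acid | OOC(=O)c1cccc(Cl)c1 | starting material
7 | rac-2-(4-bromo-2-{[tri(propan-2-yl)silyl]oxy}phenyl)-2-[(tert-butyldimethylsilyl)oxy]oxirane (silyloxyoxirane) | CC(C)(C)[Si](C)(C)OC1(CO1)c1ccc(Br)cc1O[Si](C(C)C)(C(C)C)C(C)C | intermediate
8 | 1-(4-bromo-2-{[tri(propan-2-yl)silyl]oxy}phenyl)-2-[(tert-butyldimethylsilyl)oxy]ethanone | CC(C)(C)[Si](C)(C)OCC(=O)c1ccc(Br)cc1O[Si](C(C)C)(C(C)C)C(C)C | intermediate
9 | tributyl(ethenyl)stannane | C=C[Sn](CCCC)(CCCC)CCCC | starting material
10 | 2-[(tert-butyldimethylsilyl)oxy]-1-(4-ethenyl-2-{[tri(propan-2-yl)silyl]oxy}phenyl)ethanone | CC(C)(C)[Si](C)(C)OCC(=O)c1ccc(C=C)cc1O[Si](C(C)C)(C(C)C)C(C)C | intermediate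
11 | trimethylsulfoxonium chloride | C[S+](C)(C)=O.[Cl-] | starting material
12 | dimethyloxosulfonium methylide | C[S+](C)(=O)[CH2-] | intermediate
13 | (2S)-1-[(tert-butyldimethylsilyl)oxy]-3-(dimethyloxosulfonio)-2-(4-ethenyl-2-{[tri(propan-2-yl)silyl]oxy}phenyl)propan-2-olate (sulfoxonium betaine, metal-bound in the flask) | CC(C)(C)[Si](C)(C)OC[C@@]([O-])(c1ccc(C=C)cc1O[Si](C(C)C)(C(C)C)C(C)C)C[S+](C)(C)=O | intermediate
14 | tert-butyl{[(2R)-2-(4-ethenyl-2-{[tri(propan-2-yl)silyl]oxy}phenyl)oxiran-2-yl]methoxy}dimethylsilane | CC(C)(C)[Si](C)(C)OC[C@@]1(c2ccc(C=C)cc2O[Si](C(C)C)(C(C)C)C(C)C)CO1 | intermediate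
15 | 5-ethenyl-2-[(2S)-2-(hydroxymethyl)oxiran-2-yl]phenol | OC[C@@]1(c2ccc(C=C)cc2O)CO1 | intermediate
16 | 3-methylbutanoic anhydride | CC(C)CC(=O)OC(=O)CC(C)C | starting material
17 | [(2R)-2-{4-ethenyl-2-[(3-methylbutanoyl)oxy]phenyl}oxiran-2-yl]methyl 3-methylbutanoate | CC(C)CC(=O)OC[C@@]1(c2ccc(C=C)cc2OC(=O)CC(C)C)CO1 | intermediate
18 | ozone | [O-][O+]=O | starting material
19 | [(2R)-2-{2-[(3-methylbutanoyl)oxy]-4-(1,2,4-trioxolan-3-yl)phenyl}oxiran-2-yl]methyl 3-methylbutanoate (secondary ozonide, both epimers at the trioxolane carbon) | CC(C)CC(=O)OC[C@@]1(c2ccc(C3OCOO3)cc2OC(=O)CC(C)C)CO1 | intermediate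
20 | [(2R)-2-{4-formyl-2-[(3-methylbutanoyl)oxy]phenyl}oxiran-2-yl]methyl 3-methylbutanoate | CC(C)CC(=O)OC[C@@]1(c2ccc(C=O)cc2OC(=O)CC(C)C)CO1 | target

**Step count and risks**

Total step count: 9. Longest linear sequence: 8 steps (steps 1–4 and 6–9, from 1 to 20); step 5 is a one-step side branch that joins at step 6.

The three steps most likely to fail:

Step 6. The catalyst is tuned for methyl ketones, so facial discrimination may be poor with the larger CH2OSi arm, and the ortho-silyloxy group may slow addition to the hindered carbonyl so that enolisation by the ylide competes. The fallback replaces methylene transfer to C=O by oxygen transfer to C=C. It sets out from 10, which Wittig methylenation (Ph3PCH3Br, KN(SiMe3)2, THF, 0 °C) should convert into tert-butyl{[2-(4-ethenyl-2-{[tri(propan-2-yl)silyl]oxy}phenyl)prop-2-en-1-yl]oxy}dimethylsilane F1. Mild acid methanolysis (PPTS, MeOH, rt) should remove only the primary silyl group and give 2-(4-ethenyl-2-{[tri(propan-2-yl)silyl]oxy}phenyl)prop-2-en-1-ol F2. Sharpless asymmetric epoxidation (Ti(OiPr)4, diethyl L-(+)-tartrate, tBuOOH, 4 Å MS, CH2Cl2, −20 °C) should then give [(2S)-2-(4-ethenyl-2-{[tri(propan-2-yl)silyl]oxy}phenyl)oxiran-2-yl]methanol F3; the sense follows the rule for 2-substituted allylic alcohols, and the aryl vinyl group, not being allylic to a hydroxyl, should stay untouched. Buffered fluoride (Bu4NF, AcOH, THF, 0 °C) brings the sequence back to the route at 15.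

Step 7. Once the aryl silyl group is lost, the ortho-phenol or its phenoxide can open the neighbouring benzylic epoxide, by intramolecular attack or by ionisation toward an ortho-quinone methide, which would destroy or racemise the stereocentre before acylation. The fallback never leaves the phenol free beside the epoxide. It sets out from 14: one equivalent of Bu4NF in THF at −40 °C should cleave only the aryl silyl ether, and the phenoxide is trapped in the same flask with 16 to give 2-[(2R)-2-{[(tert-butyldimethylsilyl)oxy]methyl}oxiran-2-yl]-5-ethenylphenyl 3-methylbutanoate F4. The primary silyl ether is then removed under non-basic conditions (Et3N·3HF, THF, rt) to give 5-ethenyl-2-[(2S)-2-(hydroxymethyl)oxiran-2-yl]phenyl 3-methylbutanoate F5. Acylation with 16, Et3N and DMAP returns to the route at 17.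

Step 3. The silyloxyoxirane may be intercepted by 3-chlorobenzoic acid or lose silicon before the silyl shift, giving mixtures of silylated and free hydroxy ketone, and excess peracid may begin a Baeyer–Villiger oxidation of the product. The fallback replaces epoxidation and silyl shift by dihydroxylation. It sets out from 5: catalytic OsO4 with N-methylmorpholine N-oxide in aqueous acetone at 0 °C should dihydroxylate the enol ether and, after collapse of the silylated hemiketal, give 1-(4-bromo-2-{[tri(propan-2-yl)silyl]oxy}phenyl)-2-hydroxyethanone F6. Silylation (tBuMe2SiCl, imidazole, DMF, rt) returns to the route at 8.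

**Further compounds**

F1 | step 6 | tert-butyl{[2-(4-ethenyl-2-{[tri(propan-2-yl)silyl]oxy}phenyl)prop-2-en-1-yl]oxy}dimethylsilane | C=C(CO[Si](C)(C)C(C)(C)C)c1ccc(C=C)cc1O[Si](C(C)C)(C(C)C)C(C)C
F2 | step 6 | 2-(4-ethenyl-2-{[tri(propan-2-yl)silyl]oxy}phenyl)prop-2-en-1-ol | C=C(CO)c1ccc(C=C)cc1O[Si](C(C)C)(C(C)C)C(C)C
F3 | step 6 | [(2S)-2-(4-ethenyl-2-{[tri(propan-2-yl)silyl]oxy}phenyl)oxiran-2-yl]methanol | OC[C@@]1(c2ccc(C=C)cc2O[Si](C(C)C)(C(C)C)C(C)C)CO1
F4 | step 7 | 2-[(2R)-2-{[(tert-butyldimethylsilyl)oxy]methyl}oxiran-2-yl]-5-ethenylphenyl 3-methylbutanoate | CC(C)(C)[Si](C)(C)OC[C@@]1(c2ccc(C=C)cc2OC(=O)CC(C)C)CO1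
F5 | step 7 | 5-ethenyl-2-[(2S)-2-(hydroxymethyl)oxiran-2-yl]phenyl 3-methylbutanoate | OC[C@@]1(c2ccc(C=C)cc2OC(=O)CC(C)C)CO1
F6 | step 3 | 1-(4-bromo-2-{[tri(propan-2-yl)silyl]oxy}phenyl)-2-hydroxyethanone | OCC(=O)c1ccc(Br)cc1O[Si](C(C)C)(C(C)C)C(C)C
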